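The synthesis rests on opening ring A at its C5–C6 ethano bridge and ring B at C4a–C8a (octahydronaphthalene locants: C1 carries the side chain, C7 the exocyclic methylene). One palladium-catalysed operation converts an acyclic 2-bromo-1,7-enyne into the bicycle: 6-exo-dig carbopalladation, Stille capture of a 1-ethoxyvinyl unit and thermal 6π-electrocyclisation, which unites the two terminal methylene carbons C5 and C6 of a hexatriene, two alkene termini of like polarity. Hydrolysis gives the ring A enone, whose γ-carbons C4a and C1 equilibrate to the all-equatorial isomer, so the precursor needs stereocontrol only at C3/C4 and C1′/C2′ and may be a C1 epimer mixture.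

Key step: step 10

Remarks
- Locants: core C1 (side chain), C2, C3 (OAc), C4 (CH3), C4a, C5, C6, C7 (=CH2), C8, C8a; side chain C1′ (CH3), C2′ (OAc), C3′ (C=O), C4′=C5′.
- Assumption: compounds 1, 3, 4, 9, 11, 20 and all named reagents are commercial; 3 is used as freshly distilled monomer.
- From step 5 to step 10 C1 is carried as a mixture of epimers (left undefined in the SMILES), because step 10 equilibrates it.

Step 1
Reactants: 1 (R)-but-3-yn-2-ol
Product: 2 (R)-but-3-yn-2-yl methanesulfonate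
Conditions: MsCl, Et3N, CH2Cl2, −78 → 0 °C
Reagents that add atoms: methanesulfonyl chloride, CS(=O)(=O)Cl
Why: O-sulfonylation (mesylation) leaves the C–O bond intact, so the (R) centre that later becomes C4 is retained.

Step 2
Reactants: 3 ethyl glyoxylate; 4 cis-but-2-ene
Product: 7 ethyl (2R,3S)-2-hydroxy-3-methylpent-4-enoate, via (Z)-but-2-enylpotassium 5 (not isolated), via (Z)-crotyldiisopinocampheylborane 6 (not isolated)
Conditions: 4, n-BuLi, KOt-Bu, THF, −78 → −45 °C; (+)-Ipc2BOMe [from (−)-α-pinene], −78 °C; BF3·OEt2; 3, −78 °C; then NaBO3·4H2O, THF/H2O, rt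
Reagents that add atoms: none
Why: Brown crotylboration through a closed chair transition state: the (Z)-crotyl geometry sets the syn C1′/C2′ relationship and the isopinocampheyl groups direct attack to the Re face of the glyoxylate carbonyl, which should give the (2R,3S) ester.

Step 3
Reactants: 7 ethyl (2R,3S)-2-hydroxy-3-methylpent-4-enoate
Product: 8 ethyl (2R,3S)-2-[(tert-butyldimethylsilyl)oxy]-3-methylpent-4-enoate
Conditions: TBSCl, imidazole, DMF, rt
Reagents that add atoms: tert-butyldimethylsilyl chloride, CC(C)(C)[Si](C)(C)Cl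
Why: Standard O-silylation; the ether keeps the C2′ oxygen from closing a lactol onto the C3 aldehyde formed in step 5.

Step 4
Reactants: 8 silyl ether; 9 (E)-but-2-enal
Product: 10 ethyl (2R,3S,4E)-2-[(tert-butyldimethylsilyl)oxy]-3-methyl-6-oxohex-4-enoate
Conditions: second-generation Hoveyda–Grubbs catalyst (3 mol %), CH2Cl2, 40 °C
Reagents that add atoms: none
Why: Olefin cross-metathesis of a terminal alkene with an electron-poor partner should give the (E)-enal with loss of propene, adding C2 and C3 without touching C1′.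

Step 5
Reactants: 10 enal; 11 ethynyltri(propan-2-yl)silane
Product: 12 ethyl (2R,3S)-2-[(tert-butyldimethylsilyl)oxy]-3-methyl-4-(2-oxoethyl)-6-[tri(propan-2-yl)silyl]hex-5-ynoate (C4 epimers; C4 of this chain is C1 of the target)
Conditions: [Rh(OAc)(C2H4)2]2 (2.5 mol %), (R)-DTBM-SEGPHOS (6 mol %), MeOH, 40 °C
Reagents that add atoms: none
Why: Rhodium-catalysed conjugate alkynylation of an enal (1,4-addition of an alkynylrhodium species, with the bulky silyl group and phosphine suppressing alkyne dimerisation and 1,2-addition); the new centre C1 needs no control because step 10 equilibrates it.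

Step 6
Reactants: 12 β-alkynyl aldehyde; 2 (R)-but-3-yn-2-yl methanesulfonate
Product: 14 ethyl (2R,3S,6R,7S)-2-[(tert-butyldimethylsilyl)oxy]-6-hydroxy-3,7-dimethyl-4-{[tri(propan-2-yl)silyl]ethynyl}non-8-ynoate, via (P)-buta-1,2-dienyl(ethyl)zinc 13 (not isolated)
Conditions: Pd(OAc)2 (5 mol %), PPh3 (5 mol %), Et2Zn (3 equiv), THF, −78 → −20 °C
Reagents that add atoms: none
Why: Marshall propargylation: zerovalent palladium ionises 2 with inversion (anti SN2′), transmetalation gives the (P)-allenylzinc, and its addition through a cyclic SE2′ transition state should give the anti homopropargylic alcohol with C4 (S) and C3 (R) under reagent control.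

Step 7
Reactants: 14 homopropargylic alcohol
Product: 15 ethyl (2R,3S,6R,7S)-2,6-bis[(tert-butyldimethylsilyl)oxy]-3,7-dimethyl-4-{[tri(propan-2-yl)silyl]ethynyl}non-8-ynoate
Conditions: TBSOTf, 2,6-lutidine, CH2Cl2, 0 °C
Reagents that add atoms: tert-butyldimethylsilyl trifluoromethanesulfonate, CC(C)(C)[Si](C)(C)OS(=O)(=O)C(F)(F)F
Why: Silyl triflate silylation of the hindered secondary alcohol shields the hydroxyl from the Lewis acidic bromoborane of step 8.

Step 8
Reactants: 15 bis-silyl diyne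
Product: 17 ethyl (2R,3S,6R,7R)-8-bromo-2,6-bis[(tert-butyldimethylsilyl)oxy]-3,7-dimethyl-4-{[tri(propan-2-yl)silyl]ethynyl}non-8-enoate, via (Z)-2-bromoalkenyl-9-BBN adduct 16 (not isolated)
Conditions: B-bromo-9-borabicyclo[3.3.1]nonane, CH2Cl2, 0 °C; then AcOH, 0 °C → rt
Reagents that add atoms: B-bromo-9-borabicyclo[3.3.1]nonane, BrB1C2CCCC1CCC2
Why: Haloboration: syn addition of B–Br to the only terminal alkyne places bromine on the internal carbon C4a (the silylalkyne is inert), and protodeboronation with acetic acid should leave the 2-bromoalk-1-ene.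

Step 9
Reactants: 17 bromoalkene
Product: 19 ethyl (2R,3S,6R,7R)-8-bromo-2,6-bis[(tert-butyldimethylsilyl)oxy]-4-ethynyl-3,7-dimethylnon-8-enoate, via silver acetylide 18 (not isolated)
Conditions: AgF, MeOH, rt, dark; then 1 M HCl
Reagents that add atoms: none
Why: Silver-mediated protodesilylation cleaves the C(sp)–Si bond selectively (π-activation of the alkyne, fluoride on silicon) while the silyl ethers should survive, and acid protonates the silver acetylide.

Step 10
Reactants: 19 bromo-enyne; 20 tributyl(1-ethoxyethenyl)stannane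
Product: 23 ethyl (2R,3S)-2-hydroxy-3-[(1S,3R,4S,4aS)-3-hydroxy-4-methyl-7-oxo-1,2,3,4,4a,5,6,7-octahydronaphthalen-1-yl]butanoate, via 2-ethoxytriene 21 (not isolated), via bicyclic ethoxydiene 22 (not isolated)
Conditions: Pd(PPh3)4 (5 mol %), toluene, 100 °C; then 48% aq HF, MeCN, rt; then DBU, CH2Cl2, rt
Reagents that add atoms: water, O
Why: Oxidative addition of zerovalent palladium into the C4a–Br bond is followed by syn 6-exo-dig carbopalladation of the terminal alkyne (closing ring B through C4a–C8a and placing palladium on C8 cis to C4a) and Stille transfer of the 1-ethoxyvinyl group (C7, C6), giving the (Z)-configured triene C5=C4a–C8a=C8–C7(OEt)=C6. Thermal disrotatory 6π-electrocyclisation then forms the C5–C6 σ-bond between the two terminal methylene carbons and so closes ring A; the closest known reaction type is the palladium-catalysed cyclic carbopalladation/cross-coupling/6π-electrocyclisation domino of 2-bromo-1,n-enynes. Aqueous HF hydrolyses the ethoxydiene to the conjugated enone and removes both silyl ethers. No stereocentre is fixed kinetically: C4a and C1 are γ-carbons of the enone and DBU should equilibrate them through the dienolates (as in the 6β to 6α epimerisation of steroidal 4-en-3-ones) to the isomer with C5, the side chain and the C4 methyl equatorial and the C3 hydroxyl axial, anchored by the fixed C3/C4 pair. The step needs ring closure to outrun direct coupling (secured by the intramolecular 6-exo mode) and C7 to sit cis to C4a (secured by syn addition); both triene termini are unsubstituted, so torquoselectivity is irrelevant.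

Step 11
Reactants: 23 dihydroxy enone ester
Product: 24 ethyl (2R,3S)-2-hydroxy-3-[(1S,3R,4S,4aS)-3-hydroxy-4-methyl-7-methylidene-1,2,3,4,4a,5,6,7-octahydronaphthalen-1-yl]butanoate
Conditions: Ph3PCH3Br, KOt-Bu (excess), THF, 0 °C → rt
Reagents that add atoms: methyltriphenylphosphonium bromide, C[P+](c1ccccc1)(c1ccccc1)c1ccccc1.[Br-]
Why: Wittig methylenation of the cyclohexenone carbonyl installs the C7 methylene and thereby the 1,3-diene; excess ylide covers the two hydroxyls, the ester is far less electrophilic, and C1 and C4a already hold their thermodynamic configuration.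

Step 12
Reactants: 24 diene diol ester
Product: 25 (2R,3S)-2-hydroxy-3-[(1S,3R,4S,4aS)-3-hydroxy-4-methyl-7-methylidene-1,2,3,4,4a,5,6,7-octahydronaphthalen-1-yl]-N-methoxy-N-methylbutanamide
Conditions: MeNHOMe·HCl, i-PrMgCl, THF, −20 → 0 °C
Reagents that add atoms: N,O-dimethylhydroxylamine hydrochloride, CNOC.Cl
Why: Aminolysis of the ethyl ester by the chloromagnesium amide (Weinreb amide formation) is established for free α-hydroxy esters and should leave the diene untouched.

Step 13
Reactants: 25 Weinreb amide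
Product: 26 (2S,3R)-3-hydroxy-2-[(1S,3R,4S,4aS)-3-hydroxy-4-methyl-7-methylidene-1,2,3,4,4a,5,6,7-octahydronaphthalen-1-yl]-6-methylhept-5-en-4-one
Conditions: Me2C=CHMgBr (excess), THF, 0 °C
Reagents that add atoms: (2-methylprop-1-enyl)magnesium bromide, CC(C)=C[Mg]Br
Why: Grignard addition to the Weinreb amide stops at the chelated tetrahedral adduct, which releases the β,β-dimethyl enone on work-up; the two alkoxides only consume extra reagent.

Step 14
Reactants: 26 dihydroxy enone
Product: 27 (2S,3R)-2-[(1S,3R,4S,4aS)-3-acetoxy-4-methyl-7-methylidene-1,2,3,4,4a,5,6,7-octahydronaphthalen-1-yl]-6-methyl-4-oxohept-5-en-3-yl acetate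
Conditions: Ac2O, pyridine, DMAP, CH2Cl2, rt
Reagents that add atoms: acetic anhydride, CC(=O)OC(C)=O
Why: DMAP-catalysed O-acylation of both secondary hydroxyls (C3 and C2′) should give the diacetate without affecting any stereocentre.

Compound list
1 | (R)-but-3-yn-2-ol | C#C[C@@H](C)O | starting material
2 | (R)-but-3-yn-2-yl methanesulfonate | C#C[C@@H](C)OS(C)(=O)=O | intermediate
3 | ethyl glyoxylate | O=CC(=O)OCC | starting material
4 | cis-but-2-ene | C/C=C\C | starting material
5 | (Z)-but-2-enylpotassium | C/C=C\C[K] | intermediate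
6 | (Z)-but-2-enyl-diisopinocampheylborane, isopinocampheyl groups from (−)-α-pinene | C/C=C\CB([C@H]1C[C@H]2C[C@@H]([C@@H]1C)C2(C)C)[C@H]1C[C@H]2C[C@@H]([C@@H]1C)C2(C)C | intermediate
7 | ethyl (2R,3S)-2-hydroxy-3-methylpent-4-enoate | C=C[C@H](C)[C@@H](O)C(=O)OCC | intermediate
8 | ethyl (2R,3S)-2-[(tert-butyldimethylsilyl)oxy]-3-methylpent-4-enoate | C=C[C@H](C)[C@@H](O[Si](C)(C)C(C)(C)C)C(=O)OCC | intermediate
9 | (E)-but-2-enal | C/C=C/C=O | starting material
10 | ethyl (2R,3S,4E)-2-[(tert-butyldimethylsilyl)oxy]-3-methyl-6-oxohex-4-enoate | O=C/C=C/[C@H](C)[C@@H](O[Si](C)(C)C(C)(C)C)C(=O)OCC | intermediate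
11 | ethynyltri(propan-2-yl)silane | C#C[Si](C(C)C)(C(C)C)C(C)C | starting material
12 | ethyl (2R,3S)-2-[(tert-butyldimethylsilyl)oxy]-3-methyl-4-(2-oxoethyl)-6-[tri(propan-2-yl)silyl]hex-5-ynoate, C4 epimers | O=CCC(C#C[Si](C(C)C)(C(C)C)C(C)C)[C@H](C)[C@@H](O[Si](C)(C)C(C)(C)C)C(=O)OCC | intermediate
13 | (P)-buta-1,2-dienyl(ethyl)zinc | [H]C(C)=[C@]=C([H])[Zn]CC | intermediate
14 | ethyl (2R,3S,6R,7S)-2-[(tert-butyldimethylsilyl)oxy]-6-hydroxy-3,7-dimethyl-4-{[tri(propan-2-yl)silyl]ethynyl}non-8-ynoate, C4 epimers | C#C[C@H](C)[C@H](O)CC(C#C[Si](C(C)C)(C(C)C)C(C)C)[C@H](C)[C@@H](O[Si](C)(C)C(C)(C)C)C(=O)OCC | intermediate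
15 | ethyl (2R,3S,6R,7S)-2,6-bis[(tert-butyldimethylsilyl)oxy]-3,7-dimethyl-4-{[tri(propan-2-yl)silyl]ethynyl}non-8-ynoate, C4 epimers | C#C[C@H](C)[C@H](O[Si](C)(C)C(C)(C)C)CC(C#C[Si](C(C)C)(C(C)C)C(C)C)[C@H](C)[C@@H](O[Si](C)(C)C(C)(C)C)C(=O)OCC | intermediate
16 | (Z)-2-bromoalkenyl-9-BBN adduct of 15 (boron on C9, bromine on C8 of the chain, cis) | Br/C(=C\B1C2CCCC1CCC2)[C@H](C)[C@H](O[Si](C)(C)C(C)(C)C)CC(C#C[Si](C(C)C)(C(C)C)C(C)C)[C@H](C)[C@@H](O[Si](C)(C)C(C)(C)C)C(=O)OCC | intermediate
17 | ethyl (2R,3S,6R,7R)-8-bromo-2,6-bis[(tert-butyldimethylsilyl)oxy]-3,7-dimethyl-4-{[tri(propan-2-yl)silyl]ethynyl}non-8-enoate, C4 epimers | C=C(Br)[C@H](C)[C@H](O[Si](C)(C)C(C)(C)C)CC(C#C[Si](C(C)C)(C(C)C)C(C)C)[C@H](C)[C@@H](O[Si](C)(C)C(C)(C)C)C(=O)OCC | intermediate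
18 | silver acetylide of 19 | C=C(Br)[C@H](C)[C@H](O[Si](C)(C)C(C)(C)C)CC(C#C[Ag])[C@H](C)[C@@H](O[Si](C)(C)C(C)(C)C)C(=O)OCC | intermediate
19 | ethyl (2R,3S,6R,7R)-8-bromo-2,6-bis[(tert-butyldimethylsilyl)oxy]-4-ethynyl-3,7-dimethylnon-8-enoate, C4 epimers | C=C(Br)[C@H](C)[C@H](O[Si](C)(C)C(C)(C)C)CC(C#C)[C@H](C)[C@@H](O[Si](C)(C)C(C)(C)C)C(=O)OCC | intermediate
20 | tributyl(1-ethoxyethenyl)stannane | CCCC[Sn](CCCC)(CCCC)C(=C)OCC | starting material
21 | 2-ethoxytriene: ring B cyclohexane with exocyclic methylene at C4a, (Z)-CH–C(OEt)=CH2 ylidene at C8a (C7 cis to C4a), C4 methyl, C3 silyl ether and the silylated side chain at C1 | C=C1[C@H](C)[C@H](O[Si](C)(C)C(C)(C)C)CC([C@H](C)[C@@H](O[Si](C)(C)C(C)(C)C)C(=O)OCC)/C1=C/C(=C)OCC | intermediate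
22 | bicyclic ethoxydiene: 7-ethoxy-1,2,3,4,5,6-hexahydronaphthalene (C4a=C8a, C7=C8) with C4 methyl, C3 silyl ether and the silylated side chain at C1 | CCOC1=CC2=C(CC1)[C@H](C)[C@H](O[Si](C)(C)C(C)(C)C)CC2[C@H](C)[C@@H](O[Si](C)(C)C(C)(C)C)C(=O)OCC | intermediate
23 | ethyl (2R,3S)-2-hydroxy-3-[(1S,3R,4S,4aS)-3-hydroxy-4-methyl-7-oxo-1,2,3,4,4a,5,6,7-octahydronaphthalen-1-yl]butanoate | O=C1C=C2[C@@H](CC1)[C@H](C)[C@H](O)C[C@H]2[C@H](C)[C@@H](O)C(=O)OCC | intermediate
24 | ethyl (2R,3S)-2-hydroxy-3-[(1S,3R,4S,4aS)-3-hydroxy-4-methyl-7-methylidene-1,2,3,4,4a,5,6,7-octahydronaphthalen-1-yl]butanoate | C=C1C=C2[C@@H](CC1)[C@H](C)[C@H](O)C[C@H]2[C@H](C)[C@@H](O)C(=O)OCC | intermediate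
25 | (2R,3S)-2-hydroxy-3-[(1S,3R,4S,4aS)-3-hydroxy-4-methyl-7-methylidene-1,2,3,4,4a,5,6,7-octahydronaphthalen-1-yl]-N-methoxy-N-methylbutanamide | C=C1C=C2[C@@H](CC1)[C@H](C)[C@H](O)C[C@H]2[C@H](C)[C@@H](O)C(=O)N(C)OC | intermediate
26 | (2S,3R)-3-hydroxy-2-[(1S,3R,4S,4aS)-3-hydroxy-4-methyl-7-methylidene-1,2,3,4,4a,5,6,7-octahydronaphthalen-1-yl]-6-methylhept-5-en-4-one | C=C1C=C2[C@@H](CC1)[C@H](C)[C@H](O)C[C@H]2[C@H](C)[C@@H](O)C(=O)C=C(C)C | intermediate
27 | (2S,3R)-2-[(1S,3R,4S,4aS)-3-acetoxy-4-methyl-7-methylidene-1,2,3,4,4a,5,6,7-octahydronaphthalen-1-yl]-6-methyl-4-oxohept-5-en-3-yl acetate | C=C1C=C2[C@@H](CC1)[C@H](C)[C@H](OC(C)=O)C[C@H]2[C@H](C)[C@@H](OC(C)=O)C(=O)C=C(C)C | target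

Total step count: 14. Longest linear sequence: 13 steps (steps 2 to 14; step 1 is a one-step branch that enters at step 6).

Steps most likely to fail

Step 10 (key step). The electron-rich ethoxytriene 21 may polymerise or hydrolyse faster than it electrocyclises at 100 °C. The fallback replaces the thermal pericyclic closure by an anionic one. Starting from 19, the palladium step is run at 60 °C and worked up with dilute aqueous HCl, which should give the (Z)-configured methyl dienone F1 (ring B with exocyclic methylene at C4a and 2-oxopropylidene at C8a, silyl ethers intact). Kinetic deprotonation of the methyl ketone with KN(SiMe3)2 in THF at −78 °C generates the cross-conjugated trienolate, whose C6 carbanion should add to the exocyclic C5 methylene (intramolecular 1,6-addition, an anion-accelerated ring closure) and give after protonation the bis-silyl enone F2. Aqueous HF in MeCN followed by DBU then returns the route to 23.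

Step 5. On the γ-branched enal 10, 1,2-addition or alkyne dimerisation may outpace 1,4-addition. The fallback replaces conjugate addition by allylic substitution. Starting from 8, cross-metathesis with (Z)-but-2-ene-1,4-diol (second-generation Hoveyda–Grubbs catalyst) should give the (E)-allylic alcohol F3, which ClP(O)(OEt)2 and pyridine convert into the allylic diethyl phosphate F4. Copper-catalysed γ-selective (SN2′) coupling with 11 (CuCl, LiOt-Bu, phosphine ligand, THF) places the alkyne on C1 and gives the 1,4-enyne F5. Hydroboration of the terminal vinyl group with 9-borabicyclo[3.3.1]nonane and NaBO3 oxidation lead to the primary alcohol F6, and Dess–Martin oxidation returns the route to 12.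

Step 11. Deprotonation of the enone to its dienolate, together with consumption of ylide by the hydroxyl and ester groups, may stall the olefination. The fallback replaces the ylide by an addition and elimination sequence. Starting from 23, the organocerium reagent made from Me3SiCH2MgCl and CeCl3 (THF, −78 °C; non-basic and ketone-selective over the ester) should add to C7 and give the β-hydroxysilane F7. Peterson elimination under mild acid (AcOH, THF, rt) then returns the route to 24.

Further compounds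
F1 | step 10 | (Z)-methyl dienone: ring B cyclohexane with exocyclic methylene at C4a, (Z)-2-oxopropylidene at C8a, C4 methyl, C3 silyl ether and silylated side chain at C1 | C=C1[C@H](C)[C@H](O[Si](C)(C)C(C)(C)C)CC([C@H](C)[C@@H](O[Si](C)(C)C(C)(C)C)C(=O)OCC)/C1=C/C(C)=O
F2 | step 10 | ethyl (2R,3S)-2-[(tert-butyldimethylsilyl)oxy]-3-[(1S,3R,4S,4aS)-3-[(tert-butyldimethylsilyl)oxy]-4-methyl-7-oxo-1,2,3,4,4a,5,6,7-octahydronaphthalen-1-yl]butanoate | O=C1C=C2[C@@H](CC1)[C@H](C)[C@H](O[Si](C)(C)C(C)(C)C)C[C@H]2[C@H](C)[C@@H](O[Si](C)(C)C(C)(C)C)C(=O)OCC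
F3 | step 5 | ethyl (2R,3S,4E)-2-[(tert-butyldimethylsilyl)oxy]-6-hydroxy-3-methylhex-4-enoate | OC/C=C/[C@H](C)[C@@H](O[Si](C)(C)C(C)(C)C)C(=O)OCC
F4 | step 5 | ethyl (2R,3S,4E)-2-[(tert-butyldimethylsilyl)oxy]-6-[(diethoxyphosphoryl)oxy]-3-methylhex-4-enoate | CCOP(=O)(OCC)OC/C=C/[C@H](C)[C@@H](O[Si](C)(C)C(C)(C)C)C(=O)OCC
F5 | step 5 | ethyl (2R,3S)-2-[(tert-butyldimethylsilyl)oxy]-4-ethenyl-3-methyl-6-[tri(propan-2-yl)silyl]hex-5-ynoate, C4 epimers | C=CC(C#C[Si](C(C)C)(C(C)C)C(C)C)[C@H](C)[C@@H](O[Si](C)(C)C(C)(C)C)C(=O)OCC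
F6 | step 5 | ethyl (2R,3S)-2-[(tert-butyldimethylsilyl)oxy]-4-(2-hydroxyethyl)-3-methyl-6-[tri(propan-2-yl)silyl]hex-5-ynoate, C4 epimers | OCCC(C#C[Si](C(C)C)(C(C)C)C(C)C)[C@H](C)[C@@H](O[Si](C)(C)C(C)(C)C)C(=O)OCC
F7 | step 11 | ethyl (2R,3S)-2-hydroxy-3-[(1S,3R,4S,4aS)-3,7-dihydroxy-4-methyl-7-[(trimethylsilyl)methyl]-1,2,3,4,4a,5,6,7-octahydronaphthalen-1-yl]butanoate, C7 epimers | C[Si](C)(C)CC1(O)C=C2[C@@H](CC1)[C@H](C)[C@H](O)C[C@H]2[C@H](C)[C@@H](O)C(=O)OCC
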